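(The numbers in the tables were generated by integration with constants of no real substance; noise was put on by code.)

The closed, stirred vessel holds substrate, reagent and a trace of free catalyst. The flask shares its substrate and reagent charges with spring and dusk, and its catalyst charge lies between theirs.

| setting | spring | dusk | autumn | flask |
|---|---|---|---|---|
| substrate | 0.13 M | 0.13 M | 0.26 M | 0.13 M |
| reagent | 0.26 M | 0.26 M | 0.26 M | 0.260 M |
| free catalyst | 0.44 mM | 0.98 mM | 0.65 mM | 0.65 mM |
| remark | run made earlier | run made earlier | run made earlier |  |
| time |  |  |  | 3.0 min |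

| run | time / s | product / % | substrate / % | open intermediate / % |
|---|---|---|---|---|
| spring | 10.0 | 1.2 | 85.2 | 14.0 |
| spring | 20.0 | 2.7 | 77.9 | 21.2 |
| spring | 50.0 | 8.3 | 60.6 | 31.1 |
| spring | 120 | 23.5 | 43.1 | 34.7 |
| dusk | 15.0 | 3.2 | 70.5 | 25.9 |
| dusk | 40.0 | 13.9 | 50.8 | 35.4 |
| dusk | 80.0 | 30.4 | 35.2 | 33.4 |
| dusk | 120 | 45.5 | 26.0 | 27.5 |
| autumn | 10.0 | 1.4 | 82.0 | 16.2 |
| autumn | 20.0 | 3.2 | 74.5 | 21.7 |
| autumn | 50.0 | 9.7 | 59.3 | 32.4 |
| autumn | 120 | 24.6 | 40.6 | 34.7 |

(standard deviation of a reading: 0.5 percentage points)

- what was read earlier has a scatter of 0.5 percentage points, one standard deviation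

* concentration of product at 3.0 min, in M
* concentration of substrate at 3.0 min, in M
* concentration of open intermediate at 3.0 min, in M

Substrate is the limiting reagent. Apart from that, the readings show that substrate + open intermediate + product stays close to the substrate charged, with 99.0% in dusk at 120 s, so I take this balance from the readings and reckon two of the three. I define a lifetime τ: open intermediate divided by the rate of product gain, read over the last interval of a run.

τ(spring) = 152 s, τ(dusk) = 80.7 s

Set against the catalyst charges, these two readings give an apparent order n = 0.787. For the flask I take: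

τ(flask) = τ(dusk)·(dusk catalyst/flask catalyst)^n = 111 s

So 3.0 min in the flask corresponds to 130 s of dusk. Carrying dusk forward from its last reading, I get product 49.0% and substrate 24.1%. The balance leaves open intermediate 26.9%. That is:

product 0.0637 M, substrate 0.0313 M, open intermediate 0.0350 M

The forecast, reading “Spring and dusk nearly superimpose”, gives 0.063 M, 0.031 M and 0.036 M, its open intermediate lying slightly above mine.

The flask gives 0.0641 M, 0.0321 M and 0.0336 M.

    free catalyst + open intermediate ⇌ catalyst intermediate (K = 510 M⁻¹, k = 37.0 M⁻¹ s⁻¹)
    substrate + free catalyst ⇌ free catalyst + open intermediate (K = 1.70, k = 51.0 M⁻¹ s⁻¹)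
    reagent + catalyst intermediate → free catalyst + product (k = 7.40 M⁻¹ s⁻¹)
    2 free catalyst ⇌ resting dimer (K = 1300 M⁻¹, k = 61.0 M⁻¹ s⁻¹)

At 3.00 min the flask makes open intermediate at 0.531 of the rate at which it uses it, while catalyst intermediate stands at a ratio of 0.999. Between 1.50 min and 3.00 min, τ(flask) and the mean open intermediate give a product gain of 24.5%, and the flask gains 25 percentage points. The same flask read at 80 s corresponds to 57.9 s of dusk, where dusk interpolates to 21.3% product, and that flask holds 21.3%.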